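**Remark (assumption):** 5-chlorovanillin, O-benzylvanillin, homovanillic acid and [4-(benzyloxy)-3-methoxyphenyl]acetic acid are taken as commercial. The biaryl axis has one ortho oxygen on each ring and is taken as freely rotating, so the six carbon stereocentres (3S,4R,5S in both oxolanes) are the only stereo elements.

**Retrosynthetic overview**
1. The biaryl bond is cut first: Suzuki–Miyaura union of two O-benzylated olivil halves (half A: aryl chloride on the 5-aryl ring; half B: pinacol boronate on the 3-benzyl ring), followed by hydrogenolysis of four benzyl ethers.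
2. Each oxolane (oxolan-3-ol numbering: O1, C2H2, C3(OH)(benzyl), C4H(CH2OH), C5H(aryl)) is cut at O1–C2 and at C3–C4, which leads back to an (S)-1-arylprop-2-en-1-ol and a 1-aryl-3-diazopropan-2-one.
3. Enabling feature: the tertiary carbinol C3 lies between the ring CH2 bound to O1 (an α-alkoxy ketone in retrosynthesis) and C4 with its exocyclic CH2OH. C3, C2, O1, C5, C4 and the exocyclic carbon are the six atoms of a 3-oxahex-5-enyl ketyl, and the pattern of the target (5-aryl trans to CH2OH, 3-OH trans to CH2OH) is the one that 5-exo ketyl–olefin closure gives.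
4. Order of ring formation: oxolane of half A (step 5), oxolane of half B (step 11), each closed in one flask from its two acyclic partners; the biaryl bond follows (step 13).
5. The only stereocentre brought in from outside is the benzylic carbinol of each allylic alcohol (lipase resolution); the other four are set in the two ring closures.

Key step: step 5

**Step 1**
Reactants: 1 5-chlorovanillin (3-chloro-4-hydroxy-5-methoxybenzaldehyde)
Product: 2 4-(benzyloxy)-3-chloro-5-methoxybenzaldehyde
Conditions: BnBr, K2CO3, DMF, 60 °C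
Reagents that add atoms: benzyl bromide BrCc1ccccc1
Why: Williamson ether synthesis, in which the acidic ortho-chlorophenoxide is benzylated by SN2 while the aldehyde is left alone.

**Step 2**
Reactants: 2 4-(benzyloxy)-3-chloro-5-methoxybenzaldehyde
Product: 3 racemic 1-[4-(benzyloxy)-3-chloro-5-methoxyphenyl]prop-2-en-1-ol
Conditions: CH2=CHMgBr, THF, −78 → 0 °C; aq. NH4Cl
Reagents that add atoms: vinylmagnesium bromide C=C[Mg]Br
Why: Grignard 1,2-addition to the aryl aldehyde should give the allylic alcohol as a racemate, the carbinol centre being sorted out in step 3.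

**Step 3**
Reactants: 3 racemic 1-[4-(benzyloxy)-3-chloro-5-methoxyphenyl]prop-2-en-1-ol
Product: 4 (S)-1-[4-(benzyloxy)-3-chloro-5-methoxyphenyl]prop-2-en-1-ol
Conditions: lipase PS (Burkholderia cepacia, immobilised), vinyl acetate, MTBE, 30 °C, run to about 55 % conversion; chromatography
Reagents that add atoms: none
Why: Enzymatic kinetic resolution by transesterification, in which the empirical lipase rule (aryl as large, vinyl as medium group) predicts acetylation of the R alcohol, so that the S alcohol should remain and be separated from the acetate.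

**Step 4**
Reactants: 5 [4-(benzyloxy)-3-methoxyphenyl]acetic acid
Product: 7 1-[4-(benzyloxy)-3-methoxyphenyl]-3-diazopropan-2-one, via acid chloride 6 (not isolated)
Conditions: (COCl)2, DMF (cat.), CH2Cl2, 0 → 25 °C, evaporate; then CH2N2 (3 equiv), Et2O, 0 °C
Reagents that add atoms: diazomethane C=[N+]=[N-]
Why: Acylation of diazomethane by the acid chloride (first stage of the Arndt–Eistert sequence), with excess diazomethane taking up the HCl so that no chloromethyl ketone should form.

**Step 5**
Reactants: 4 (S)-1-[4-(benzyloxy)-3-chloro-5-methoxyphenyl]prop-2-en-1-ol; 7 1-[4-(benzyloxy)-3-methoxyphenyl]-3-diazopropan-2-one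
Product: 10 (3S,4R,5S)-5-[4-(benzyloxy)-3-chloro-5-methoxyphenyl]-3-{[4-(benzyloxy)-3-methoxyphenyl]methyl}-4-(hydroxymethyl)oxolan-3-ol, via allyloxy ketone 8 (not isolated), via alkylsamarium alkoxide 9 (not isolated)
Conditions: Rh2(OAc)4 (1 mol %), toluene, 25 °C, 7 (1.1 equiv) added over 2 h; then SmI2 (3.5 equiv), THF–HMPA (10:1), 0 °C, 20 min; then dry O2, −40 → 0 °C; PPh3; aq. NH4Cl
Reagents that add atoms: dioxygen O=O
Why: Rh2(OAc)4 converts 7 into a rhodium carbenoid that is attacked by the hydroxyl of 4, and proton transfer within the oxonium ylide (carbenoid O–H insertion) forms the O1–C2 bond of ketone 8; SmI2–HMPA then reduces the ketone to a ketyl radical anion that adds to the inner carbon of the vinyl group and so forms the C3–C4 bond, a second electron transfer gives the primary alkylsamarium 9, and O2 converts its C–Sm bond into the C–O bond of the CH2OH group. The closest known reaction types are the Rh2(OAc)4-catalysed O–H insertion of α-diazoketones into secondary alcohols and the SmI2–HMPA ketyl–olefin cyclization of unactivated olefinic ketones with capture of the organosamarium by electrophiles, oxygen among them. The one ring closes in the 5-exo-trig mode of a 3-oxahex-5-enyl ketyl. C4 is set by the chair-like transition state of 5-exo hexenyl radical closure, in which the aryl group on C5 lies pseudo-equatorial and therefore ends trans to the exocyclic CH2; C3 is set because the bulky, electron-rich O–Sm(HMPA)n group turns away from the alkene, which puts the hydroxyl trans and the benzyl group cis to the CH2OH branch; the preset S centre of 4 (C5) is not touched and controls both. The step needs O–H insertion to outrun sigmatropic rearrangement of the allyl oxonium ylide and attack of the carbenoid on its own arene (slow addition of 7 to the alcohol, the fastest trap), ring closure to outrun loss of the allylic alkoxide from the ketyl (no proton source, fast 5-exo closure), and the aryl chloride to survive (aryl chlorides should be inert to SmI2–HMPA at 0 °C).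

**Step 6**
Reactants: 11 4-(benzyloxy)-3-methoxybenzaldehyde (O-benzylvanillin)
Product: 12 racemic 1-[4-(benzyloxy)-3-methoxyphenyl]prop-2-en-1-ol
Conditions: CH2=CHMgBr, THF, −78 → 0 °C; aq. NH4Cl
Reagents that add atoms: vinylmagnesium bromide C=C[Mg]Br
Why: Grignard 1,2-addition to the aldehyde should give the racemic allylic alcohol, which is resolved in step 7.

**Step 7**
Reactants: 12 racemic 1-[4-(benzyloxy)-3-methoxyphenyl]prop-2-en-1-ol
Product: 13 (S)-1-[4-(benzyloxy)-3-methoxyphenyl]prop-2-en-1-ol
Conditions: lipase PS (Burkholderia cepacia, immobilised), vinyl acetate, MTBE, 30 °C, run to about 55 % conversion; chromatography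
Reagents that add atoms: none
Why: Lipase-catalysed kinetic resolution as in step 3, which should acetylate the R alcohol and leave the S alcohol.

**Step 8**
Reactants: 14 homovanillic acid ((4-hydroxy-3-methoxyphenyl)acetic acid)
Product: 15 (3-chloro-4-hydroxy-5-methoxyphenyl)acetic acid
Conditions: NCS (1.0 equiv), MeCN, 0 → 25 °C
Reagents that add atoms: N-chlorosuccinimide O=C1CCC(=O)N1Cl
Why: Electrophilic aromatic chlorination directed by the free phenol, whose para position is blocked, so that substitution should go ortho to the hydroxyl as in the halogenation of vanillin.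

**Step 9**
Reactants: 15 (3-chloro-4-hydroxy-5-methoxyphenyl)acetic acid
Product: 17 [4-(benzyloxy)-3-chloro-5-methoxyphenyl]acetic acid, via benzyl ester 16 (not isolated)
Conditions: BnBr (2.2 equiv), K2CO3, DMF, 60 °C; then NaOH, H2O–MeOH–THF, 50 °C; HCl to pH 2
Reagents that add atoms: benzyl bromide BrCc1ccccc1
Why: Williamson O-benzylation of phenoxide and carboxylate followed by saponification, which should cleave only the benzyl ester because the aryl benzyl ether is stable to hydroxide.

**Step 10**
Reactants: 17 [4-(benzyloxy)-3-chloro-5-methoxyphenyl]acetic acid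
Product: 19 1-[4-(benzyloxy)-3-chloro-5-methoxyphenyl]-3-diazopropan-2-one, via acid chloride 18 (not isolated)
Conditions: (COCl)2, DMF (cat.), CH2Cl2, 0 → 25 °C, evaporate; then CH2N2 (3 equiv), Et2O, 0 °C
Reagents that add atoms: diazomethane C=[N+]=[N-]
Why: Acylation of diazomethane by the acid chloride as in step 4 (first stage of the Arndt–Eistert sequence).

**Step 11**
Reactants: 13 (S)-1-[4-(benzyloxy)-3-methoxyphenyl]prop-2-en-1-ol; 19 1-[4-(benzyloxy)-3-chloro-5-methoxyphenyl]-3-diazopropan-2-one
Product: 22 (3S,4R,5S)-5-[4-(benzyloxy)-3-methoxyphenyl]-3-{[4-(benzyloxy)-3-chloro-5-methoxyphenyl]methyl}-4-(hydroxymethyl)oxolan-3-ol, via allyloxy ketone 20 (not isolated), via alkylsamarium alkoxide 21 (not isolated)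
Conditions: Rh2(OAc)4 (1 mol %), toluene, 25 °C, 19 (1.1 equiv) added over 2 h; then SmI2 (3.5 equiv), THF–HMPA (10:1), 0 °C, 20 min; then dry O2, −40 → 0 °C; PPh3; aq. NH4Cl
Reagents that add atoms: dioxygen O=O
Why: The same one-flask carbenoid O–H insertion, SmI2 ketyl–olefin cyclization (5-exo-trig) and oxygenation as in step 5, in which the chair-like transition state with the aryl group pseudo-equatorial and the O–Sm group turned away from the alkene should set C4 and C3 from the preset S carbinol of 13.

**Step 12**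
Reactants: 22 (3S,4R,5S)-5-[4-(benzyloxy)-3-methoxyphenyl]-3-{[4-(benzyloxy)-3-chloro-5-methoxyphenyl]methyl}-4-(hydroxymethyl)oxolan-3-ol
Product: 23 (3S,4R,5S)-5-[4-(benzyloxy)-3-methoxyphenyl]-3-{[4-(benzyloxy)-3-methoxy-5-(4,4,5,5-tetramethyl-1,3,2-dioxaborolan-2-yl)phenyl]methyl}-4-(hydroxymethyl)oxolan-3-ol
Conditions: B2pin2, Pd2(dba)3 (2 mol %), XPhos (8 mol %), KOAc, 1,4-dioxane, 100 °C
Reagents that add atoms: bis(pinacolato)diboron CC1(C)OB(OC1(C)C)B1OC(C)(C)C(C)(C)O1
Why: Miyaura borylation, in which the zerovalent palladium–XPhos catalyst adds oxidatively to the aryl chloride and acetate-assisted transmetalation from B2pin2 and reductive elimination follow, with the two free hydroxyls left alone.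

**Step 13**
Reactants: 10 (3S,4R,5S)-5-[4-(benzyloxy)-3-chloro-5-methoxyphenyl]-3-{[4-(benzyloxy)-3-methoxyphenyl]methyl}-4-(hydroxymethyl)oxolan-3-ol; 23 the pinacol boronate of half B
Product: 24 tetra-O-benzyl ether of the target (both oxolanes 3S,4R,5S)
Conditions: Pd(OAc)2 (5 mol %), SPhos (10 mol %), K3PO4, toluene–H2O (10:1), 90 °C
Reagents that add atoms: none
Why: Suzuki–Miyaura coupling with SPhos, a ligand made for electron-rich ortho-substituted aryl chlorides, should join the two halves, and since each ring carries only one ortho oxygen no stable axis of chirality arises.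

**Step 14**
Reactants: 24 tetra-O-benzyl ether of the target
Product: 25 CNP0269573.1 (target)
Conditions: H2 (1 atm), 10 % Pd/C, EtOAc–MeOH (1:1), 25 °C
Reagents that add atoms: none
Why: Hydrogenolysis of the four aryl benzyl ethers under mild neutral conditions should leave the oxolane C–O bonds, the tertiary alcohols and all six stereocentres unchanged.

**Compound list**
1 | 5-chlorovanillin | COc1cc(C=O)cc(Cl)c1O | starting material
2 | 4-(benzyloxy)-3-chloro-5-methoxybenzaldehyde | COc1cc(C=O)cc(Cl)c1OCc1ccccc1 | intermediate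
3 | racemic 1-[4-(benzyloxy)-3-chloro-5-methoxyphenyl]prop-2-en-1-ol | COc1cc(C(O)C=C)cc(Cl)c1OCc1ccccc1 | intermediate
4 | (S)-1-[4-(benzyloxy)-3-chloro-5-methoxyphenyl]prop-2-en-1-ol | O[C@H](c1cc(OC)c(OCc2ccccc2)c(Cl)c1)C=C | intermediate
5 | [4-(benzyloxy)-3-methoxyphenyl]acetic acid | OC(=O)Cc1ccc(OCc2ccccc2)c(OC)c1 | starting material
6 | [4-(benzyloxy)-3-methoxyphenyl]acetyl chloride | ClC(=O)Cc1ccc(OCc2ccccc2)c(OC)c1 | intermediate
7 | 1-[4-(benzyloxy)-3-methoxyphenyl]-3-diazopropan-2-one | [N-]=[N+]=CC(=O)Cc1ccc(OCc2ccccc2)c(OC)c1 | intermediate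
8 | allyloxy ketone: 1-[4-(benzyloxy)-3-methoxyphenyl]-3-{[(1S)-1-[4-(benzyloxy)-3-chloro-5-methoxyphenyl]prop-2-en-1-yl]oxy}propan-2-one | O=C(Cc1ccc(OCc2ccccc2)c(OC)c1)CO[C@H](c1cc(OC)c(OCc2ccccc2)c(Cl)c1)C=C | intermediate
9 | alkylsamarium alkoxide: derivative of 10 with SmI2 units of trivalent samarium on the tertiary oxygen and on the exocyclic CH2 carbon | COc1cc(C[C@@]2(O[Sm](I)I)CO[C@H](c3cc(OC)c(OCc4ccccc4)c(Cl)c3)[C@H]2C[Sm](I)I)ccc1OCc1ccccc1 | intermediate
10 | (3S,4R,5S)-5-[4-(benzyloxy)-3-chloro-5-methoxyphenyl]-3-{[4-(benzyloxy)-3-methoxyphenyl]methyl}-4-(hydroxymethyl)oxolan-3-ol (half A) | COc1cc(C[C@@]2(O)CO[C@H](c3cc(OC)c(OCc4ccccc4)c(Cl)c3)[C@H]2CO)ccc1OCc1ccccc1 | intermediate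
11 | 4-(benzyloxy)-3-methoxybenzaldehyde | COc1cc(C=O)ccc1OCc1ccccc1 | starting material
12 | racemic 1-[4-(benzyloxy)-3-methoxyphenyl]prop-2-en-1-ol | COc1cc(C(O)C=C)ccc1OCc1ccccc1 | intermediate
13 | (S)-1-[4-(benzyloxy)-3-methoxyphenyl]prop-2-en-1-ol | O[C@H](c1ccc(OCc2ccccc2)c(OC)c1)C=C | intermediate
14 | homovanillic acid | COc1cc(CC(O)=O)ccc1O | starting material
15 | (3-chloro-4-hydroxy-5-methoxyphenyl)acetic acid | COc1cc(CC(O)=O)cc(Cl)c1O | intermediate
16 | benzyl [4-(benzyloxy)-3-chloro-5-methoxyphenyl]acetate | COc1cc(CC(=O)OCc2ccccc2)cc(Cl)c1OCc1ccccc1 | intermediate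
17 | [4-(benzyloxy)-3-chloro-5-methoxyphenyl]acetic acid | COc1cc(CC(O)=O)cc(Cl)c1OCc1ccccc1 | intermediate
18 | [4-(benzyloxy)-3-chloro-5-methoxyphenyl]acetyl chloride | COc1cc(CC(Cl)=O)cc(Cl)c1OCc1ccccc1 | intermediate
19 | 1-[4-(benzyloxy)-3-chloro-5-methoxyphenyl]-3-diazopropan-2-one | COc1cc(CC(=O)C=[N+]=[N-])cc(Cl)c1OCc1ccccc1 | intermediate
20 | allyloxy ketone: 1-[4-(benzyloxy)-3-chloro-5-methoxyphenyl]-3-{[(1S)-1-[4-(benzyloxy)-3-methoxyphenyl]prop-2-en-1-yl]oxy}propan-2-one | O=C(Cc1cc(OC)c(OCc2ccccc2)c(Cl)c1)CO[C@H](c1ccc(OCc2ccccc2)c(OC)c1)C=C | intermediate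
21 | alkylsamarium alkoxide: derivative of 22 with SmI2 units of trivalent samarium on the tertiary oxygen and on the exocyclic CH2 carbon | COc1cc(C[C@@]2(O[Sm](I)I)CO[C@H](c3ccc(OCc4ccccc4)c(OC)c3)[C@H]2C[Sm](I)I)cc(Cl)c1OCc1ccccc1 | intermediate
22 | (3S,4R,5S)-5-[4-(benzyloxy)-3-methoxyphenyl]-3-{[4-(benzyloxy)-3-chloro-5-methoxyphenyl]methyl}-4-(hydroxymethyl)oxolan-3-ol | COc1cc(C[C@@]2(O)CO[C@H](c3ccc(OCc4ccccc4)c(OC)c3)[C@H]2CO)cc(Cl)c1OCc1ccccc1 | intermediate
23 | pinacol boronate of half B: (3S,4R,5S)-5-[4-(benzyloxy)-3-methoxyphenyl]-3-{[4-(benzyloxy)-3-methoxy-5-(4,4,5,5-tetramethyl-1,3,2-dioxaborolan-2-yl)phenyl]methyl}-4-(hydroxymethyl)oxolan-3-ol | COc1cc(C[C@@]2(O)CO[C@H](c3ccc(OCc4ccccc4)c(OC)c3)[C@H]2CO)cc(B5OC(C)(C)C(C)(C)O5)c1OCc1ccccc1 | intermediate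
24 | tetra-O-benzyl ether of the target (both oxolanes 3S,4R,5S; biaryl bond between the 5-aryl ring of half A and the 3-benzyl ring of half B) | COc1cc(C[C@@]2(O)CO[C@H](c3cc(OC)c(OCc4ccccc4)c(-c4cc(C[C@@]5(O)CO[C@H](c6ccc(OCc7ccccc7)c(OC)c6)[C@H]5CO)cc(OC)c4OCc4ccccc4)c3)[C@H]2CO)ccc1OCc1ccccc1 | intermediate
25 | CNP0269573.1 | COc1cc(C[C@@]2(O)CO[C@H](c3cc(OC)c(O)c(-c4cc(C[C@@]5(O)CO[C@H](c6ccc(O)c(OC)c6)[C@H]5CO)cc(OC)c4O)c3)[C@H]2CO)ccc1O | target

**Step count and risks**
Total steps: 14. Longest linear sequence: 7 steps (14 → 15 → 17 → 19 → 22 → 23 → 24 → 25).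

Step 5. The carbenoid may be diverted before proton transfer (sigmatropic rearrangement of the allyl oxonium ylide or its enol, or attack on its own electron-rich arene). The ketyl may expel the allylic alkoxide instead of cyclizing. The alkylsamarium may be protonated before oxygen capture, which would leave a methyl group. The fallback sets out from 4, builds the two bonds in separate known steps and comes back at 10. O-Propargylation (NaH, propargyl bromide, THF) should give the propargyl ether F1. Epoxidation of the vinyl group (mCPBA, NaHCO3, CH2Cl2) should give the oxiranyl propargyl ether F2, both oxirane epimers being usable. Cp2TiCl (from Cp2TiCl2 and Zn, THF) opens the oxirane homolytically to the secondary radical, which closes 5-exo-dig onto the alkyne trans to the aryl group; this should give the 4-methylene oxolane alcohol F3 with its CH2OH already in place. Dimethyldioxirane (acetone, 0 °C) should add oxygen to the exocyclic alkene from the face away from the neighbouring CH2OH and give the spiro-epoxide F4. [4-(Benzyloxy)-3-methoxyphenyl]magnesium bromide (3 equiv) with CuI (10 mol %) in THF at −30 °C opens F4 at its CH2 group and returns to 10.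

Step 11. The same three processes as in step 5 threaten it, and in addition electron transfer from the nearby ketyl to the chloroarene of the ketone half may cost the chlorine. The fallback sets out from 13 and comes back at 22 by the same sequence of known steps: propargyl ether F5, oxiranyl propargyl ether F6, 4-methylene oxolane alcohol F7 (Cp2TiCl), spiro-epoxide F8 (dimethyldioxirane). Copper-catalysed opening of F8 with [4-(benzyloxy)-3-chloro-5-methoxyphenyl]magnesium bromide then returns to 22; here the chloroarene never meets a one-electron reductant.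

Step 8. Chlorination may also go para to the methoxy group or run on to a dichloride, giving a mixture that is hard to separate. The fallback sets out from 2, in which the chlorine position is fixed by the commercial aldehyde, and comes back at 17. Wittig methoxymethylenation (Ph3P=CHOMe from the phosphonium chloride and KOtBu, THF) should give the enol ether F9. Mild hydrolysis (aq. HCl, THF) should give the arylacetaldehyde F10. Pinnick oxidation (NaClO2, NaH2PO4, 2-methyl-2-butene, t-BuOH–H2O) returns to 17, so steps 8 and 9 are bypassed.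

**Further compounds**
F1 | step 5 | 2-(benzyloxy)-1-chloro-3-methoxy-5-[(1S)-1-(prop-2-yn-1-yloxy)prop-2-en-1-yl]benzene | C#CCO[C@H](c1cc(OC)c(OCc2ccccc2)c(Cl)c1)C=C
F2 | step 5 | 2-{[4-(benzyloxy)-3-chloro-5-methoxyphenyl](prop-2-yn-1-yloxy)methyl}oxirane, benzylic centre as in 4, both oxirane epimers | C#CCO[C@H](c1cc(OC)c(OCc2ccccc2)c(Cl)c1)C1CO1
F3 | step 5 | [(2S,3R)-2-[4-(benzyloxy)-3-chloro-5-methoxyphenyl]-4-methylideneoxolan-3-yl]methanol | C=C1CO[C@H](c2cc(OC)c(OCc3ccccc3)c(Cl)c2)[C@H]1CO
F4 | step 5 | {6-[4-(benzyloxy)-3-chloro-5-methoxyphenyl]-1,5-dioxaspiro[2.4]heptan-7-yl}methanol, oxirane oxygen cis to the aryl group and trans to CH2OH, aryl trans to CH2OH | C1[C@@]2(O1)CO[C@H](c3cc(OC)c(OCc4ccccc4)c(Cl)c3)[C@H]2CO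
F5 | step 11 | 1-(benzyloxy)-2-methoxy-4-[(1S)-1-(prop-2-yn-1-yloxy)prop-2-en-1-yl]benzene | C#CCO[C@H](c1ccc(OCc2ccccc2)c(OC)c1)C=C
F6 | step 11 | 2-{[4-(benzyloxy)-3-methoxyphenyl](prop-2-yn-1-yloxy)methyl}oxirane, benzylic centre as in 13, both oxirane epimers | C#CCO[C@H](c1ccc(OCc2ccccc2)c(OC)c1)C1CO1
F7 | step 11 | [(2S,3R)-2-[4-(benzyloxy)-3-methoxyphenyl]-4-methylideneoxolan-3-yl]methanol | C=C1CO[C@H](c2ccc(OCc3ccccc3)c(OC)c2)[C@H]1CO
F8 | step 11 | {6-[4-(benzyloxy)-3-methoxyphenyl]-1,5-dioxaspiro[2.4]heptan-7-yl}methanol, oxirane oxygen cis to the aryl group and trans to CH2OH, aryl trans to CH2OH | C1[C@@]2(O1)CO[C@H](c3ccc(OCc4ccccc4)c(OC)c3)[C@H]2CO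
F9 | step 8 | 2-(benzyloxy)-1-chloro-3-methoxy-5-(2-methoxyethenyl)benzene (E and Z) | COC=Cc1cc(OC)c(OCc2ccccc2)c(Cl)c1
F10 | step 8 | [4-(benzyloxy)-3-chloro-5-methoxyphenyl]acetaldehyde | O=CCc1cc(OC)c(OCc2ccccc2)c(Cl)c1
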